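The constants used here are those of an exercise, and the outcome is calculated.

Start from the end of the run.

    nucleophile + acid set free ⇌ protonated nucleophile, settled at all times (K1 = 37600 M⁻¹)
    acid set free + free base ⇌ salt of the base, settled at all times (K2 = 11000 M⁻¹)
    protic impurity + free base → quenched reagent (k3 = 0.124 M⁻¹ min⁻¹)
    electrophile + nucleophile → acid set free + product (k4 = 0.0105 M⁻¹ min⁻¹)
    solid base ⇌ free base, rate k5*(cs5 - [free base]) while solid is left; crystals form when [free base] > cs5 (cs5 = 8.6 mM, k5 = 7.22 × 10⁻⁴ min⁻¹)

electrophile 0.020 M; solid base 0.0220 M; protic impurity 4.00 mM; time 10 d

- the concentration of nucleophile at which the part of the electrophile that has reacted at 10 d is just 70%, in M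

- solid base is a solid; its amount is given per volume of the solution
- the amount of nucleophile is what is sought; it is there from the start
- at the start none of the solid base is in solution
- run time (flask): 10 d

Keep the books on the electrophile. At 70% of its charge, 14.0 mM has become product, so the flask has also spent 14.0 mM of nucleophile and set free 14.0 mM of acid. At a given free nucleophile level the electrophile decays pseudo-first-order, so the time course enters the target through one average. The logarithm of the inverse of the unreacted part, divided by 0.0105 M⁻¹ min⁻¹ times 10 d, gives b̄ = 7.96 mM, the mean free nucleophile that the target demands over the run.

The free level falls, so I guess that it ends at 3.98 mM, half of b̄; the rest of my reckoning hangs on this guess. Taking free base at its solubility 8.6 mM, I get a half-life for the protic impurity of 0.451 d, far shorter than the run, so I book its 4.00 mM against the base. The two balances split the acid as protonated nucleophile to salt of the base in the ratio 1.58, which puts 5.42 mM on the base and 8.58 mM on the nucleophile. In this reckoning the free acid is 0.0573 mM, far less than the 14.0 mM set free, so I leave it off the books. The base entries come to 18.0 mM, less than the 0.0220 M charged, so by this reckoning 4.00 mM of solid stays. The nucleophile entries close at 26.6 mM.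

The forecast is 0.025 M, a little below my figure, on these grounds: “Both equilibria are strong, so the acid sits on the nucleophile and on dissolved base”.

The simulation gives 0.0259 M, and the forecast stands within its margin. In that flask the electrophile half-life of 3.8 d at 1.71 d corresponds to 12.2 mM of free nucleophile, above b̄ of 7.96 mM, while at 10.0 d the 13.7% of the charge still free is 3.55 mM, below b̄. The 44.1% of the electrophile used by 2.50 d, a quarter of the time, already stands for 48.3% of the exposure b̄ times 10 d.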